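4 questions stand over these flasks; answer them with one quantity, reckoned by hand.

    substrate ⇌ intermediate A (K1 = 2.7, k1 = 0.058 s⁻¹)
    intermediate A ⇌ intermediate B (K2 = 0.53, k2 = 0.26 s⁻¹)
    target → over-reaction product (k3 = 0.0077 s⁻¹)
    intermediate A → target (k4 = 0.0087 s⁻¹)

the same everywhere: substrate 1.0 M
- winter: a single well-mixed tank run continuously and read at steady state, 500 s in it on average
- dusk: everything together in a closed stirred flask, run for 100 s; time 100 s
- dawn: a single well-mixed tank run continuously and read at steady state, 100 s in it on average

- the set-up with the highest share of target in all that became target or over-reaction product, at the outlet or at the end ("none" if the first two lie within 2 percentage points) (winter / dusk / dawn / none)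
- share of target in all that became target or over-reaction product, at the outlet or at the end, winter
- share of target in all that became target or over-reaction product, at the outlet or at the end, dusk
- share of target in all that became target or over-reaction product, at the outlet or at the end, dawn

Begin with a tank at steady state. Over-reaction product is made at 0.0077 s⁻¹ times c(target), and it leaves at c(over-reaction product) divided by the mean stay. Divide one rate by the other, set the quotient to one, and the clock drops out: c(over-reaction product)/c(target) equals the rate constant times the stay. For dawn this gives 0.770. Call this product of the over-reaction constant and the time target has stayed the exposure. The share, or selectivity towards target, in such a steady tank, fed with neither target nor over-reaction product, is then one over one plus the exposure. So dawn gives 56.5%, and winter, with exposure 3.85, gives 20.6%.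

Now reckon dusk, the closed flask, in two ways. First, borrow the tank rule and give target an average age of 50.0 s, so an exposure of 0.385, which gives 72.2%. Second, suppose target is made at a steady rate, so that its ages spread evenly from nothing to the full run. Averaging the surviving fraction over those ages gives one minus exp(−exposure), divided by the exposure, with the full 0.770: 69.7%. The first way stands higher than the second, and it cheats: its rule was built on a vessel with an outflow, and dusk has none. I commit to the second, which makes the winner dusk.

The forecast also names dusk, with 20.6% for winter, 70.7% for dusk and 56.5% for dawn, holding that “In a steady tank the share depends only on how long target sits exposed to over-reaction”. Its dusk figure stands slightly above mine.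

The simulation gives dusk, with 20.6% in winter, 70.9% in dusk and 56.5% in dawn. In winter, the turning of intermediate A into intermediate B makes no difference to the share. Use the exposure once more: winter's outlet holds 13.9% target, so its over-reaction product should stand near 53.5% of the substrate charged.

Take the dusk flask read at 40 s. Its exposure is 0.308, and evenly spread ages give 86.1%. The computed share there is 88.3%.

The rate constants stand for no real mixture; no experiment stands behind them.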